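Time is the column I hold fixed: I read the percent of product in one run against another at the same minute.

| flask | substrate | enzyme | added ligand | remark |
|---|---|---|---|---|
| dusk | 0.080 M | 12 µM | 28 µM | run made earlier |
| spring | 0.18 M | 12 µM | 28 µM | run made earlier |
| dawn | 0.12 M | 18 µM | 28 µM | run made earlier |
| flask | 0.12 M | 12 µM | 28 µM |  |

| run | time / min | product / % |
|---|---|---|
| dusk | 0.833 | 3 |
| dusk | 2.50 | 9 |
| dusk | 5.00 | 18 |
| dusk | 6.00 | 21 |
| dusk | 10.0 | 32 |
| dusk | 12.0 | 38 |
| dusk | 15.0 | 45 |
| spring | 2.50 | 11 |
| spring | 5.00 | 17 |
| spring | 6.00 | 22 |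
| spring | 10.0 | 34 |
| spring | 12.0 | 38 |
| spring | 15.0 | 51 |
| dawn | 1.33 | 11 |
| dawn | 2.50 | 23 |
| dawn | 5.00 | 37 |
| dawn | 8.00 | 52 |
| dawn | 15.0 | 72 |

(standard deviation of a reading: 1.5 percentage points)

- factor on the rate of making product when 30% of the substrate are converted if enzyme is charged twice over
- factor on the rate when 30% of the substrate are converted if enzyme is charged at 120 µM instead

At 10.0 min the dusk run shows 32% and the spring run 34%, although the spring run holds 0.18 M substrate against 0.080 M, so I treat substrate as pseudo-first-order, with k the negative logarithm of the unconverted fraction per minute.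

At 15.0 min the dusk run gives 0.0399 /min and the dawn run 0.0849 /min. That is a factor of 2.13 on k for a factor of 1.50 on enzyme, a steeper rise than the charge. Substrate differs between these two runs as well, 0.12 M against 0.080 M, but I have just treated k as free of substrate, so I put the factor down to enzyme. I therefore take free enzyme, concentration c, as the working form, with added ligand holding the rest one to one as idle complex.

The spare ligand s, ligand minus enzyme charged, is 16.0 µM in the dusk run and 10.0 µM in the dawn run. I give both runs one dissociation constant K_d, let c scale with k, and drop the term in c times c. My reading is then c = 0.661 µM at 12 µM enzyme, which is also the flask's charge, and K_d = 0.970 µM.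

At 24.0 µM enzyme the binding quadratic gives 2.94 µM free, so I expect a factor of 4.45.

At 120 µM the ligand becomes the limiting reagent, and I carry the overflow W, enzyme charged minus ligand charged: 92.0 µM. Dividing W by c, I expect 139.

The forecast says 5.2 (4.3 to 6.5) and 250 (130 to 620), both higher than mine, from 0.36 µM free enzyme at 12 µM charged: “The latter is poorly fixed because it depends on the small free enzyme concentration.”

The simulation gives 4.21 for the doubled charge and 116 for 120 µM.

    substrate + enzyme → product + enzyme, rate k1*[substrate]^1.5*[enzyme]/(1 + ([substrate]/Kh1)^1.5) (0.207 M, k = 2.29 × 10⁵ /M^1.5/min)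
    enzyme + added ligand ⇌ idle complex, settled at all times (K = 8.40 × 10⁵ /M)

In the flask, enzyme stands at 6.62% of its charge at 2.00 min and 6.62% at 20.0 min, which is 0.794 µM free. The overflow 92.0 µM divided by that free enzyme is 116.

The earlier runs and the new flask stem from a simulated flask from invented constants, and the scatter is random.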